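## Analysis of the target

The target is a germacranolide: a ten-membered carbocycle C1–C10, trans-fused at C6/C7 to an α-methylene-γ-butyrolactone (ring O, C6, C7, C11, C12, with C11=C13). The carbocycle holds two trisubstituted alkenes, C1=C10 (C14 aldehyde on C10) and C4=C5 (C15 hydroxymethyl on C4). In both, the ring carbons are cis (C2 cis to C9, C3 cis to C6), which is E by the sequence rules. The stereocentres C6, C7 and C8 are contiguous and all R: H6 and H7 are trans on the lactone, and the C7–C11 bond and the C8 oxygen are anti in the zigzag C6–C7–C8–C9. The methylene lactone and the enal are Michael acceptors, C7–H is doubly allylic, and the C8 isovalerate has to survive the cleavage of another ester. The synthesis is hard because of the medium ring and because O8 lies γ to both acyl carbons C12 and C14, so a free C8 hydroxyl lactonises onto either one. The strategy rests on the unit O–C6–C5=C4–C15–O: lactone oxygen, alkene and C15 oxygen form a 2-ene-1,4-dioxygen pattern. That pattern is what 1,4-oxidation of a diene C6=C5–C4=C15 leaves when the C12 carboxylate is the nucleophile at C6.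

## Retrosynthetic reasoning

**C15–O acyl bond (35 from 34).** The diene oxidation leaves C15 as an acetate, so the last step only removes it. The forward reaction has to tell a primary allylic acetate from the secondary isovalerate, the lactone and two Michael acceptors, which calls for a neutral, enzymatic hydrolysis.

**C14 and C11=C13 adjustments (34 from 32 from 31).** The aldehyde is carried as the thioester of 31 because a thioester stabilises the C10 carbanion for ring closure and can later be reduced without touching lactone or esters. The exocyclic methylene is carried as the amine adduct (28 to 32) and released through the ammonium salt 33, because a C10 carbanion would otherwise add to C13 in a six-membered mode.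

**C1=C10 (31 from 30, and back through 29 and 28 to 27).** The ring is cut at the trisubstituted enoate. An intramolecular Horner–Wadsworth–Emmons olefination gives C2 trans to the carbonyl group, which is the ring-cis geometry needed, and both partners (C1 aldehyde from the silyl ether, C10 phosphonate) are inert spectators earlier on.

**O–C6 and O–C15 (27 from 25 and 26).** Both C–O bonds of the 2-ene-1,4-dioxygen unit are cut at once. This returns the acyclic dienoic acid 25 and acetic acid 26, removes the C6 stereocentre and the lactone ring, and makes the C5=C6 geometry of 25 irrelevant. The forward step must close the lactone trans to the C8 chain and place C6 trans to C15 across C4=C5.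

**C4–C5 (25 from 19 and 24).** An sp2–sp2 coupling joins the alkenyl chloride 19 to the 2-borylalkene 24. A chloride is chosen because it is the one alkenyl halide that survives the carbonylation that makes 19.

**C11–C12 (19 from 18).** The acrylic acid comes from the terminal alkyne of 18 by Markovnikov hydroxycarbonylation. It is introduced only after O8 is acylated, because a C12 acyl group γ to a free O8 would lactonise. It is also introduced after the C10 carbanion chemistry, for which an acrylate would be a Michael acceptor, and before the diene exists, because a palladium hydride would attack a diene.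

**O8–acyl and C9–C10 (18 from 16 and 17; 16 from 15; 15 from 11 and 14; 14 from 12 and 13).** C10 enters as the soft carbanion of 14, and C9 must therefore be the electrophile. A β-acyloxy halide would be too sluggish, so the primary triflate 11 with O8 silylated is used, and the silyl group is exchanged for the isovalerate (from 17) right after.

**C7–C11 (11 from 9 via 10; 9 from 8; 8 from 5 and 6 via 7).** The alkynyl group is delivered to C7 of the trans epoxy alcohol 5 with inversion. This gives the anti relation of C7–C11 and O8 directly, and the primary hydroxyl becomes the C9 leaving group. An anti-selective propargylation of a C8 aldehyde with C6 as a CH2O branch was not used: it would set C6 and O8 anti in the chain C11–C7–C8–C9, where the target needs them syn. It would also force C6 through a β-acyloxy aldehyde.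

**Epoxide and chlorodiene (5 from 4; 4 from 3; 3 from 1 and 2).** Reagent-controlled epoxidation of the dienol 4 sets the absolute configuration. The chlorovinyl group is already C5=C6, so C6 never has to be an alcohol or an aldehyde next to the acid.

**Boronate (24 from 23; 23 from 21 via 22; 21 from 20).** The 1,1-disubstituted alkenylboronate comes from the alkyne of 20 by bromoboration, protonolysis and borylation.

## Alternatives that were turned down

**Alternative 1: anionic oxy-Cope ring expansion.** The C8–C9 bond of the ring is disconnected, which leads back to a terpene-derived tertiary cyclohexenol with two alkenyl arms. In the forward step its potassium alkoxide undergoes the [3,3] shift: C8–C9 forms, C1–C6 breaks, and the enolate is protonated to the cyclodecadienone A1. In its favour, there is no macrocyclisation, the start is from the chiral pool, and both ring alkenes come out ring-cis from the sigmatropic step. Against it, A1 still lacks C11–C13, the lactone, the C6 and C7 stereocentres and the C15 oxygen. These would have to be added on a flexible, transannularly reactive ring: alkylation at C7 next to the ketone, ketone reduction, lactonisation, methylenation, allylic oxidation of a methyl group beside two trisubstituted alkenes, and an ether-to-isovalerate exchange. On ring formation this alternative is stronger than the chosen route, which depends on a medium-ring olefination. The chosen route offers in exchange C7 and C8 set in an acyclic system by reagent control, and C6–O, the lactone and C15–O made in one step.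

**Alternative 2: three-component nickel coupling.** C5–C6 and C3–C4 are cut. A zerovalent nickel catalyst joins an α-branched C6 aldehyde, a propargyl silyl ether and an alkylzinc halide by syn addition across the alkyne, giving the allylic alcohol A2; no ring is formed. In its favour are high convergence, a C4=C5 geometry fixed mechanistically and not by an equilibrium, and C15 oxygen arriving with the alkyne. Against it, C6 is set only by Felkin-type induction from C7 in a β,γ-unsaturated aldehyde that epimerises and conjugates easily. Alkyne regiochemistry is open, the phosphonoacetate C–H is acidic towards the organozinc, and lactone and macrocycle are still to be made, with C12 raised from the alcohol level. On alkene geometry this alternative is the stronger one. The chosen route answers with a C6 centre that is created together with the lactone from a robust carboxylic acid.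

**Alternative 3: macrocyclic Horner–Wadsworth–Emmons olefination as the key step.** C1=C10 is cut. A lithium salt and an amidine base condense the C10 phosphonothioacetate with the C1 aldehyde to give A3, with the lactone masked as a disilylated 2-methylene-1,4-diol. In its favour, the reaction type is known, the hardest ring closure is met on a substrate free of Michael acceptors, and no untested step is needed; on that point it is stronger than the chosen route. Against it, the seco compound must already carry C6 and C4=C5, which costs an extra stereocontrolled C–C bond construction. After closure the lactone still needs selective desilylation, a two-stage oxidation of C12 beside an enethioate, lactonisation and ether cleavage at C15. The chosen route uses the same olefination downstream and so shares its risk, but reaches it with fewer redox and protecting-group steps, at the price of the amine mask.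

Key step: step 16

Remark on the chemistry: the phosphonate carbon C10 (compounds 15 to 30) and C11 of the amine adducts (28 to 33) are carried as epimer mixtures and left undefined in the SMILES; both centres become sp2 before the target. Germacrane numbering of the target is used for all intermediates.

## Route

Step 1
Reactants: 1 (E)-1,2-dichloroethene; 2 prop-2-yn-1-ol
Product: 3 (E)-5-chloropent-4-en-2-yn-1-ol
Conditions: Pd(PPh3)4 (cat.), CuI (cat.), n-BuNH2, Et2O, 25 °C, excess 1
Reagents that add atoms: none
Why: Sonogashira coupling; oxidative addition into one C–Cl bond of 1 retains the E geometry, and the excess of 1 should keep the second chloride from reacting.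

Step 2
Reactants: 3 (E)-5-chloropent-4-en-2-yn-1-ol
Product: 4 (2E,4E)-5-chloropenta-2,4-dien-1-ol
Conditions: NaAlH2(OCH2CH2OMe)2, THF, 0 °C
Reagents that add atoms: none
Why: trans-Hydroalumination of the propargylic alcohol, directed by the aluminium alkoxide, gives the E allylic alcohol on protonolysis; the vinyl chloride is remote from the directing oxygen and should survive at 0 °C.

Step 3
Reactants: 4 (2E,4E)-5-chloropenta-2,4-dien-1-ol
Product: 5 [(2R,3R)-3-[(E)-2-chloroethenyl]oxiran-2-yl]methanol
Conditions: Ti(OiPr)4 (cat.), D-(−)-diisopropyl tartrate (cat.), t-BuOOH, 4 Å MS, CH2Cl2, −20 °C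
Reagents that add atoms: tert-butyl hydroperoxide, CC(C)(C)OO
Why: Sharpless asymmetric epoxidation; only the allylic C=C is bound through the titanium alkoxide, and the D-tartrate complex delivers oxygen to the face that gives the (2R,3R) epoxide. This fixes C8 and, before inversion, C7.

Step 4
Reactants: 5 [(2R,3R)-3-[(E)-2-chloroethenyl]oxiran-2-yl]methanol; 6 ethynyltrimethylsilane
Product: 8 (2S,3R)-3-[(E)-2-chloroethenyl]-5-(trimethylsilyl)pent-4-yne-1,2-diol, via diethyl[(trimethylsilyl)ethynyl]aluminium 7 (not isolated)
Conditions: 6, n-BuLi, toluene, 0 °C; Et2AlCl; then 5, 0 to 25 °C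
Reagents that add atoms: diethylaluminium chloride, CC[Al](Cl)CC (its Et2Al group is found in 7 only)
Why: Alkynylalane opening of a 2,3-epoxy alcohol; the aluminium alkoxide of the primary hydroxyl directs the alkynyl group to the distal, allylically activated carbon C7, which is attacked with inversion. The trans epoxide therefore gives the C7–C11 bond and the C8 oxygen anti in the chain C6–C7–C8–C9, with C8 untouched.

Step 5
Reactants: 8 (2S,3R)-3-[(E)-2-chloroethenyl]-5-(trimethylsilyl)pent-4-yne-1,2-diol
Product: 9 (2S,3R)-3-[(E)-2-chloroethenyl]pent-4-yne-1,2-diol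
Conditions: K2CO3 (cat.), MeOH, 25 °C
Reagents that add atoms: none
Why: Base-catalysed methanolysis of the alkynyl C–Si bond (protodesilylation); the diol and the vinyl chloride are inert.

Step 6
Reactants: 9 (2S,3R)-3-[(E)-2-chloroethenyl]pent-4-yne-1,2-diol
Product: 11 (2S,3R)-3-[(E)-2-chloroethenyl]-2-[(triethylsilyl)oxy]pent-4-yn-1-yl trifluoromethanesulfonate, via hydroxy monotriflate 10 (not isolated)
Conditions: (CF3SO2)2O, 2,6-lutidine, CH2Cl2, −78 °C; then Et3SiOSO2CF3, −78 to −40 °C; used at once
Reagents that add atoms: trifluoromethanesulfonic anhydride, O=S(=O)(OS(=O)(=O)C(F)(F)F)C(F)(F)F; triethylsilyl trifluoromethanesulfonate, CC[Si](CC)(CC)OS(=O)(=O)C(F)(F)F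
Why: Sulfonylation at −78 °C is selective for the primary hydroxyl; silylating the secondary hydroxyl in the same flask blocks epoxide formation and gives a β-silyloxy triflate reactive enough for C-alkylation.

Step 7
Reactants: 12 (diethoxyphosphoryl)acetic acid; 13 ethanethiol
Product: 14 S-ethyl 2-(diethoxyphosphoryl)ethanethioate
Conditions: DCC, DMAP (cat.), CH2Cl2, 0 to 25 °C
Reagents that add atoms: none
Why: Steglich-type thioesterification through the O-acylisourea and the acylpyridinium ion.

Step 8
Reactants: 11 (2S,3R)-3-[(E)-2-chloroethenyl]-2-[(triethylsilyl)oxy]pent-4-yn-1-yl trifluoromethanesulfonate; 14 S-ethyl 2-(diethoxyphosphoryl)ethanethioate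
Product: 15 S-ethyl (4R,5R)-5-[(E)-2-chloroethenyl]-2-(diethoxyphosphoryl)-4-[(triethylsilyl)oxy]hept-6-ynethioate
Conditions: 14 (2.5 equiv), NaH (2.4 equiv), THF, 0 °C; then 11, 0 to 25 °C
Reagents that add atoms: none
Why: SN2 alkylation of the sodium salt of a phosphonoacetate-type C–H acid by a primary triflate forms C9–C10; the stabilised carbanion is used in excess to suppress dialkylation and leaves the silyl ether, the alkyne C–H and the vinyl chloride alone. C10 forms as both epimers, which is immaterial.

Step 9
Reactants: 15 S-ethyl (4R,5R)-5-[(E)-2-chloroethenyl]-2-(diethoxyphosphoryl)-4-[(triethylsilyl)oxy]hept-6-ynethioate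
Product: 16 S-ethyl (4R,5R)-5-[(E)-2-chloroethenyl]-2-(diethoxyphosphoryl)-4-hydroxyhept-6-ynethioate
Conditions: HF·pyridine, pyridine, THF, 0 °C; used at once
Reagents that add atoms: none
Why: Fluoride-assisted cleavage of the secondary triethylsilyl ether under buffered, weakly acidic conditions; no alkoxide is formed, so addition of the γ-hydroxyl to the thioester should be slow.

Step 10
Reactants: 16 S-ethyl (4R,5R)-5-[(E)-2-chloroethenyl]-2-(diethoxyphosphoryl)-4-hydroxyhept-6-ynethioate; 17 isovaleric anhydride
Product: 18 S-ethyl (4R,5R)-5-[(E)-2-chloroethenyl]-2-(diethoxyphosphoryl)-4-[(3-methylbutanoyl)oxy]hept-6-ynethioate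
Conditions: DMAP (cat.), pyridine, CH2Cl2, 0 °C
Reagents that add atoms: none
Why: DMAP-catalysed acylation; intermolecular acyl transfer from the acylpyridinium ion is expected to outrun five-ring lactonisation onto the thioester. O8 is capped here, before any C12 acyl group exists that could lactonise onto it.

Step 11
Reactants: 18 S-ethyl (4R,5R)-5-[(E)-2-chloroethenyl]-2-(diethoxyphosphoryl)-4-[(3-methylbutanoyl)oxy]hept-6-ynethioate
Product: 19 (3R,4R)-3-[(E)-2-chloroethenyl]-6-(diethoxyphosphoryl)-7-(ethylsulfanyl)-2-methylidene-4-[(3-methylbutanoyl)oxy]-7-oxoheptanoic acid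
Conditions: Pd(OAc)2 (cat.), 2-(diphenylphosphino)pyridine, MeSO3H (cat.), CO (20 bar), H2O, acetone, 50 °C
Reagents that add atoms: carbon monoxide, [C-]#[O+]; water, O
Why: Palladium-catalysed Markovnikov hydroxycarbonylation of a terminal alkyne; a Pd–H adds with palladium at the internal carbon C11, CO inserts and water cleaves the acyl complex to the 2-substituted acrylic acid. The alkenyl chloride does not undergo oxidative addition with this arylphosphine catalyst.

Step 12
Reactants: 20 pent-4-yn-1-ol
Product: 21 tert-butyl(pent-4-yn-1-yloxy)diphenylsilane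
Conditions: t-BuPh2SiCl, imidazole, CH2Cl2, 25 °C
Reagents that add atoms: tert-butyl(chloro)diphenylsilane, CC(C)(C)[Si](Cl)(c1ccccc1)c1ccccc1
Why: Silylation of a primary alcohol; the tert-butyldiphenylsilyl ether is chosen because it has to survive acetic acid in step 16.

Step 13
Reactants: 21 tert-butyl(pent-4-yn-1-yloxy)diphenylsilane
Product: 23 [(4-bromopent-4-en-1-yl)oxy](tert-butyl)diphenylsilane, via bromoalkenylborane 22 (not isolated)
Conditions: B-bromo-9-BBN, CH2Cl2, 0 °C; then AcOH, 0 to 25 °C
Reagents that add atoms: B-bromo-9-borabicyclo[3.3.1]nonane, BrB1C2CCCC1CCC2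
Why: Bromoboration of the terminal alkyne (syn addition, boron at the terminal carbon, bromine at the internal one), then protonolysis of the C–B bond with retention, gives the 2-bromo-1-alkene.

Step 14
Reactants: 23 [(4-bromopent-4-en-1-yl)oxy](tert-butyl)diphenylsilane
Product: 24 tert-butyldiphenyl{[4-(4,4,5,5-tetramethyl-1,3,2-dioxaborolan-2-yl)pent-4-en-1-yl]oxy}silane
Conditions: B2pin2, PdCl2(PPh3)2 (cat.), PPh3, KOPh, toluene, 50 °C
Reagents that add atoms: bis(pinacolato)diboron, CC1(C)OB(OC1(C)C)B1OC(C)(C)C(C)(C)O1
Why: Miyaura borylation of an alkenyl bromide with KOPh as base gives the 1,1-disubstituted alkenylboronate without touching the silyl ether.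

Step 15
Reactants: 19 (3R,4R)-3-[(E)-2-chloroethenyl]-6-(diethoxyphosphoryl)-7-(ethylsulfanyl)-2-methylidene-4-[(3-methylbutanoyl)oxy]-7-oxoheptanoic acid; 24 tert-butyldiphenyl{[4-(4,4,5,5-tetramethyl-1,3,2-dioxaborolan-2-yl)pent-4-en-1-yl]oxy}silane
Product: 25 (3R,4R)-3-[(1E)-6-[(tert-butyldiphenylsilyl)oxy]-3-methylidenehex-1-en-1-yl]-6-(diethoxyphosphoryl)-7-(ethylsulfanyl)-2-methylidene-4-[(3-methylbutanoyl)oxy]-7-oxoheptanoic acid
Conditions: Pd(OAc)2 (cat.), SPhos, K3PO4, THF–H2O, 40 °C; then work-up at pH 3
Reagents that add atoms: none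
Why: Suzuki–Miyaura coupling forms C4–C5; the electron-rich biarylphosphine allows oxidative addition of the alkenyl chloride at 40 °C with retention of the E geometry, which is not needed later. The acid and the C10–H are carried as potassium salts, which shields the thioester from hydroxide, and acidification returns 25.

Step 16
Reactants: 25 (3R,4R)-3-[(1E)-6-[(tert-butyldiphenylsilyl)oxy]-3-methylidenehex-1-en-1-yl]-6-(diethoxyphosphoryl)-7-(ethylsulfanyl)-2-methylidene-4-[(3-methylbutanoyl)oxy]-7-oxoheptanoic acid; 26 acetic acid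
Product: 27 S-ethyl (4R)-4-[(2R,3R)-2-[(1E)-2-(acetoxymethyl)-5-[(tert-butyldiphenylsilyl)oxy]pent-1-en-1-yl]-4-methylidene-5-oxooxolan-3-yl]-2-(diethoxyphosphoryl)-4-[(3-methylbutanoyl)oxy]butanethioate
Conditions: Pd(OAc)2 (10 mol %), p-benzoquinone (2 equiv), LiOAc (3 equiv), AcOH, 25 °C, chloride-free
Reagents that add atoms: lithium acetate, [Li+].CC(=O)[O-] (same acetate pool as 26)
Why: Proposed new method: divalent palladium from Pd(OAc)2 binds the diene C6=C5–C4=C15 and the C12 carboxylate adds to the terminus C6 on the face opposite the metal, a 5-exo-trig closure (ring O, C6, C7, C11, C12) that leaves a π-allyl over C5–C4–C15; acetate then adds to the unsubstituted terminus C15 anti to the metal and p-benzoquinone returns zerovalent palladium to the divalent state. The closest known reaction type is the palladium/benzoquinone 1,4-acyloxylation of conjugated dienes in acetic acid, including its lactonising variant with a tethered carboxylic acid and external acetate; not yet shown is an acyclic 2-alkyl diene whose internal nucleophile is an acrylic acid, hence the label. The only new stereocentre, C6, is controlled by C7: carboxylate addition to the coordinated diene is reversible in acetic acid, and the closure that puts the C5 alkenyl group trans to the C8 chain avoids the eclipsing of the cis arrangement, so the trans lactone should accumulate. The geometry of C4=C5 is set at the π-allyl stage: π–σ–π shifts equilibrate the syn and anti forms, the syn form (C6 on the side of C3) should be favoured, and attack at C15 then leaves C6 trans to C15 as in the target. Because C6 loses its alkene geometry on attack and the allyl equilibrates, both C5=C6 isomers of 25 should converge. 1,4- rather than 1,2-addition is expected because C5 is secondary and flanked by the electron-withdrawing lactone oxygen while C15 is primary; chloride must be absent, since it would enter as the second nucleophile, and the acidic medium keeps the phosphonothioacetate protonated and the silyl ether intact.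

Step 17
Reactants: 27 S-ethyl (4R)-4-[(2R,3R)-2-[(1E)-2-(acetoxymethyl)-5-[(tert-butyldiphenylsilyl)oxy]pent-1-en-1-yl]-4-methylidene-5-oxooxolan-3-yl]-2-(diethoxyphosphoryl)-4-[(3-methylbutanoyl)oxy]butanethioate
Product: 28 dimethylamine adduct of 27 at C13 (4-[(dimethylamino)methyl]oxolanone)
Conditions: Me2NH (2 M in THF, 1.5 equiv), THF, 0 °C
Reagents that add atoms: dimethylamine, CNC
Why: Conjugate (Michael) addition of the secondary amine to the exocyclic methylene lactone, much faster at 0 °C than aminolysis of the S-alkyl thioester; it removes the acceptor to which the C10 carbanion could add in a six-membered mode in step 20. The new centre C11 is temporary and not controlled.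

Step 18
Reactants: 28 dimethylamine adduct of 27
Product: 29 C1 alcohol (desilylated 28)
Conditions: HF·pyridine, pyridine, THF, 0 to 25 °C
Reagents that add atoms: none
Why: Fluoride-mediated desilylation of the primary silyl ether under buffered acidic conditions that leave the acetate, the isovalerate, the thioester and the protonated amine untouched.

Step 19
Reactants: 29 C1 alcohol
Product: 30 C1 aldehyde
Conditions: Dess–Martin periodinane, CH2Cl2, 0 °C; used crude
Reagents that add atoms: none
Why: Dess–Martin oxidation of the primary alcohol to the aldehyde; the acetic acid released keeps the amine protonated, so no premature olefination should occur.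

Step 20
Reactants: 30 C1 aldehyde
Product: 31 ten-membered enethioate (amine-masked lactone, C15 acetate, C8 isovalerate)
Conditions: LiCl, DBU, MeCN, 0.5 mM (syringe pump), 25 °C
Reagents that add atoms: none
Why: Intramolecular Horner–Wadsworth–Emmons olefination under Masamune–Roush conditions at high dilution closes the ten-membered ring by forming C1=C10. Elimination places C2 trans to the thioester carbonyl, hence cis to C9, which is both the usual E outcome for 2-substituted phosphonoacetates and the less strained ring geometry; the C10 epimers converge.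

Step 21
Reactants: 31 ten-membered enethioate
Product: 32 ten-membered enal (amine-masked lactone)
Conditions: Et3SiH, Pd on carbon (10 % Pd/C), acetone, 25 °C
Reagents that add atoms: none
Why: Fukuyama reduction; palladium inserts into the C–S bond and the acylpalladium is reduced by the silane to the enal without touching the lactone, the two esters or the trisubstituted alkenes. The masked lactone offers no C11=C13 bond to a palladium hydride.

Step 22
Reactants: 32 ten-membered enal (amine-masked lactone)
Product: 34 (1(10)E,4E,6R,7R,8R)-15-acetoxy-8-(3-methylbutanoyloxy)-14-oxogermacra-1(10),4,11(13)-trien-12,6-olide, via trimethylammonium iodide 33 (not isolated)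
Conditions: MeI, MeCN, 25 °C; then NaHCO3 (aq), EtOAc, 25 °C
Reagents that add atoms: iodomethane, CI (its methyl group is found in 33 only)
Why: Exhaustive N-methylation gives the quaternary ammonium salt, whose acidic C11–H allows E1cB (Hofmann-type) elimination with hydrogencarbonate and regenerates the α-methylene lactone; the base is too weak to open the lactone or the esters.

Step 23
Reactants: 34 (1(10)E,4E,6R,7R,8R)-15-acetoxy-8-(3-methylbutanoyloxy)-14-oxogermacra-1(10),4,11(13)-trien-12,6-olide
Product: 35 (1(10)E,4E,6R,7R,8R)-15-hydroxy-8-(3-methylbutanoyloxy)-14-oxogermacra-1(10),4,11(13)-trien-12,6-olide (target)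
Conditions: Candida antarctica lipase B (immobilised), phosphate buffer pH 7, acetone, 30 °C
Reagents that add atoms: none
Why: Lipase-catalysed hydrolysis at pH 7; the unhindered primary allylic acetate should fit the active site while the branched secondary isovalerate and the lactone do not, and neutral conditions spare both Michael acceptors.

## Compound list

1 | (E)-1,2-dichloroethene | Cl/C=C/Cl | starting material
2 | prop-2-yn-1-ol | C#CCO | starting material
3 | (E)-5-chloropent-4-en-2-yn-1-ol | OCC#C/C=C/Cl | intermediate
4 | (2E,4E)-5-chloropenta-2,4-dien-1-ol | OC/C=C/C=C/Cl | intermediate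
5 | [(2R,3R)-3-[(E)-2-chloroethenyl]oxiran-2-yl]methanol | OC[C@H]1O[C@@H]1/C=C/Cl | intermediate
6 | ethynyltrimethylsilane | C#C[Si](C)(C)C | starting material
7 | diethyl[(trimethylsilyl)ethynyl]aluminium, Et2AlC≡CSiMe3 (not isolated) | CC[Al](CC)C#C[Si](C)(C)C | intermediate
8 | (2S,3R)-3-[(E)-2-chloroethenyl]-5-(trimethylsilyl)pent-4-yne-1,2-diol | C[Si](C)(C)C#C[C@@H](/C=C/Cl)[C@H](O)CO | intermediate
9 | (2S,3R)-3-[(E)-2-chloroethenyl]pent-4-yne-1,2-diol | C#C[C@@H](/C=C/Cl)[C@H](O)CO | intermediate
10 | (2S,3R)-3-[(E)-2-chloroethenyl]-2-hydroxypent-4-yn-1-yl trifluoromethanesulfonate (not isolated) | C#C[C@@H](/C=C/Cl)[C@H](O)COS(=O)(=O)C(F)(F)F | intermediate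
11 | (2S,3R)-3-[(E)-2-chloroethenyl]-2-[(triethylsilyl)oxy]pent-4-yn-1-yl trifluoromethanesulfonate | C#C[C@@H](/C=C/Cl)[C@H](O[Si](CC)(CC)CC)COS(=O)(=O)C(F)(F)F | intermediate
12 | (diethoxyphosphoryl)acetic acid | OC(=O)CP(=O)(OCC)OCC | starting material
13 | ethanethiol | CCS | starting material
14 | S-ethyl 2-(diethoxyphosphoryl)ethanethioate | CCSC(=O)CP(=O)(OCC)OCC | intermediate
15 | S-ethyl (4R,5R)-5-[(E)-2-chloroethenyl]-2-(diethoxyphosphoryl)-4-[(triethylsilyl)oxy]hept-6-ynethioate (C2 epimers) | C#C[C@@H](/C=C/Cl)[C@H](O[Si](CC)(CC)CC)CC(C(=O)SCC)P(=O)(OCC)OCC | intermediate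
16 | S-ethyl (4R,5R)-5-[(E)-2-chloroethenyl]-2-(diethoxyphosphoryl)-4-hydroxyhept-6-ynethioate (C2 epimers) | C#C[C@@H](/C=C/Cl)[C@H](O)CC(C(=O)SCC)P(=O)(OCC)OCC | intermediate
17 | isovaleric anhydride (3-methylbutanoic anhydride) | CC(C)CC(=O)OC(=O)CC(C)C | starting material
18 | S-ethyl (4R,5R)-5-[(E)-2-chloroethenyl]-2-(diethoxyphosphoryl)-4-[(3-methylbutanoyl)oxy]hept-6-ynethioate (C2 epimers) | C#C[C@@H](/C=C/Cl)[C@H](OC(=O)CC(C)C)CC(C(=O)SCC)P(=O)(OCC)OCC | intermediate
19 | (3R,4R)-3-[(E)-2-chloroethenyl]-6-(diethoxyphosphoryl)-7-(ethylsulfanyl)-2-methylidene-4-[(3-methylbutanoyl)oxy]-7-oxoheptanoic acid (C6 epimers) | OC(=O)C(=C)[C@@H](/C=C/Cl)[C@H](OC(=O)CC(C)C)CC(C(=O)SCC)P(=O)(OCC)OCC | intermediate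
20 | pent-4-yn-1-ol | C#CCCCO | starting material
21 | tert-butyl(pent-4-yn-1-yloxy)diphenylsilane | C#CCCCO[Si](c1ccccc1)(c1ccccc1)C(C)(C)C | intermediate
22 | 9-[(1Z)-2-bromo-5-[(tert-butyldiphenylsilyl)oxy]pent-1-en-1-yl]-9-borabicyclo[3.3.1]nonane (not isolated) | Br/C(CCCO[Si](c1ccccc1)(c1ccccc1)C(C)(C)C)=C\B1C2CCCC1CCC2 | intermediate
23 | [(4-bromopent-4-en-1-yl)oxy](tert-butyl)diphenylsilane | C=C(Br)CCCO[Si](c1ccccc1)(c1ccccc1)C(C)(C)C | intermediate
24 | tert-butyldiphenyl{[4-(4,4,5,5-tetramethyl-1,3,2-dioxaborolan-2-yl)pent-4-en-1-yl]oxy}silane | C=C(B1OC(C)(C)C(C)(C)O1)CCCO[Si](c1ccccc1)(c1ccccc1)C(C)(C)C | intermediate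
25 | (3R,4R)-3-[(1E)-6-[(tert-butyldiphenylsilyl)oxy]-3-methylidenehex-1-en-1-yl]-6-(diethoxyphosphoryl)-7-(ethylsulfanyl)-2-methylidene-4-[(3-methylbutanoyl)oxy]-7-oxoheptanoic acid (C6 epimers; key-step precursor) | OC(=O)C(=C)[C@@H](/C=C/C(=C)CCCO[Si](c1ccccc1)(c1ccccc1)C(C)(C)C)[C@H](OC(=O)CC(C)C)CC(C(=O)SCC)P(=O)(OCC)OCC | intermediate
26 | acetic acid | CC(=O)O | starting material
27 | S-ethyl (4R)-4-[(2R,3R)-2-[(1E)-2-(acetoxymethyl)-5-[(tert-butyldiphenylsilyl)oxy]pent-1-en-1-yl]-4-methylidene-5-oxooxolan-3-yl]-2-(diethoxyphosphoryl)-4-[(3-methylbutanoyl)oxy]butanethioate (C2 epimers; key-step product) | C=C1C(=O)O[C@H](/C=C(/COC(C)=O)CCCO[Si](c2ccccc2)(c2ccccc2)C(C)(C)C)[C@H]1[C@H](OC(=O)CC(C)C)CC(C(=O)SCC)P(=O)(OCC)OCC | intermediate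
28 | S-ethyl (4R)-4-[(2R,3R)-2-[(1E)-2-(acetoxymethyl)-5-[(tert-butyldiphenylsilyl)oxy]pent-1-en-1-yl]-4-[(dimethylamino)methyl]-5-oxooxolan-3-yl]-2-(diethoxyphosphoryl)-4-[(3-methylbutanoyl)oxy]butanethioate (epimers at oxolane C4 and at the phosphonate carbon) | CN(C)CC1C(=O)O[C@H](/C=C(/COC(C)=O)CCCO[Si](c2ccccc2)(c2ccccc2)C(C)(C)C)[C@H]1[C@H](OC(=O)CC(C)C)CC(C(=O)SCC)P(=O)(OCC)OCC | intermediate
29 | S-ethyl (4R)-4-[(2R,3R)-2-[(1E)-2-(acetoxymethyl)-5-hydroxypent-1-en-1-yl]-4-[(dimethylamino)methyl]-5-oxooxolan-3-yl]-2-(diethoxyphosphoryl)-4-[(3-methylbutanoyl)oxy]butanethioate (same epimer mixtures) | CN(C)CC1C(=O)O[C@H](/C=C(/COC(C)=O)CCCO)[C@H]1[C@H](OC(=O)CC(C)C)CC(C(=O)SCC)P(=O)(OCC)OCC | intermediate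
30 | S-ethyl (4R)-4-[(2R,3R)-2-[(1E)-2-(acetoxymethyl)-5-oxopent-1-en-1-yl]-4-[(dimethylamino)methyl]-5-oxooxolan-3-yl]-2-(diethoxyphosphoryl)-4-[(3-methylbutanoyl)oxy]butanethioate (same epimer mixtures) | CN(C)CC1C(=O)O[C@H](/C=C(/COC(C)=O)CCC=O)[C@H]1[C@H](OC(=O)CC(C)C)CC(C(=O)SCC)P(=O)(OCC)OCC | intermediate
31 | S-ethyl (1(10)E,4E,6R,7R,8R)-15-acetoxy-13-(dimethylamino)-8-(3-methylbutanoyloxy)-12-oxo-11,13-dihydrogermacra-1(10),4-dien-12,6-olide-14-thioate (C11 epimers) | CN(C)CC1C(=O)O[C@@H]2/C=C(/COC(C)=O)CC/C=C(/C(=O)SCC)C[C@@H](OC(=O)CC(C)C)[C@@H]12 | intermediate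
32 | (1(10)E,4E,6R,7R,8R)-15-acetoxy-13-(dimethylamino)-8-(3-methylbutanoyloxy)-14-oxo-11,13-dihydrogermacra-1(10),4-dien-12,6-olide (C11 epimers) | CN(C)CC1C(=O)O[C@@H]2/C=C(/COC(C)=O)CC/C=C(/C=O)C[C@@H](OC(=O)CC(C)C)[C@@H]12 | intermediate
33 | trimethylammonium iodide of 32 (N-methylated at the C13 nitrogen; C11 epimers; not isolated) | C[N+](C)(C)CC1C(=O)O[C@@H]2/C=C(/COC(C)=O)CC/C=C(/C=O)C[C@@H](OC(=O)CC(C)C)[C@@H]12.[I-] | intermediate
34 | (1(10)E,4E,6R,7R,8R)-15-acetoxy-8-(3-methylbutanoyloxy)-14-oxogermacra-1(10),4,11(13)-trien-12,6-olide | C=C1C(=O)O[C@@H]2/C=C(/COC(C)=O)CC/C=C(/C=O)C[C@@H](OC(=O)CC(C)C)[C@@H]12 | intermediate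
35 | (1(10)E,4E,6R,7R,8R)-15-hydroxy-8-(3-methylbutanoyloxy)-14-oxogermacra-1(10),4,11(13)-trien-12,6-olide, CNP0345200.3 | C=C1C(=O)O[C@@H]2/C=C(/CO)CC/C=C(/C=O)C[C@@H](OC(=O)CC(C)C)[C@@H]12 | target

## Step count and least certain steps

Total: 23 steps. Longest linear sequence: 19 steps (steps 1–6, 8–11 and 15–23); steps 7 and 12–14 are side branches.

**Step 16 (key step, proposed new method).** Three things can go wrong. The anti π-allyl may be populated because C3 and C6 crowd each other on the 2-substituted allyl, which would erode the C4=C5 geometry. Acetate may add at C5 (1,2-addition). The oxypalladation may fail to equilibrate to the trans lactone, or the doubly allylic C7–H may be attacked by palladium. The fallback uses known chemistry, sets out from 25 and returns at 27. Iodolactonisation of 25 (I2, NaHCO3, MeCN, 0 °C, then equilibration in MeCN) should close the lactone at C6 and, after the usual 1,3-shift of the allylic iodide to the primary position, give S-ethyl (4R)-2-(diethoxyphosphoryl)-4-[(2R,3R)-2-[(1E)-5-[(tert-butyldiphenylsilyl)oxy]-2-(iodomethyl)pent-1-en-1-yl]-4-methylidene-5-oxooxolan-3-yl]-4-[(3-methylbutanoyl)oxy]butanethioate F1. Displacement of the iodide at C15 with AgOAc in AcOH then gives 27.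

**Step 20.** Ten-membered ring closure may lose out to oligomerisation, or the ring strain may stall the elimination. The fallback sets out from 29 and returns at 31, closing the same bond by metathesis. Aqueous formaldehyde and K2CO3 turn the phosphonate of 29 into the α-methylene thioester alcohol F2. Dess–Martin oxidation gives the aldehyde F3. Takai–Lombardo methylenation (Zn, CH2Br2, TiCl4) gives the terminal alkene F4. Ring-closing metathesis of F4 (amine protonated with TsOH; second-generation Grubbs catalyst RuCl2(H2IMes)(PCy3)(=CHPh), toluene, 80 °C, high dilution) gives 31 with loss of ethene, the ring-cis alkene being the one a medium ring should favour.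

**Step 15.** Oxidative addition into the unactivated alkenyl chloride may be slow, and the aqueous base may meanwhile hydrolyse the thioester or shift the doubly allylic C7–H. The fallback sets out from 18 and returns at 25, coupling before the acid exists. Coupling of 18 with 24 under the same catalyst gives the dienyne S-ethyl (4R,5R)-5-[(1E)-6-[(tert-butyldiphenylsilyl)oxy]-3-methylidenehex-1-en-1-yl]-2-(diethoxyphosphoryl)-4-[(3-methylbutanoyl)oxy]hept-6-ynethioate F5. Bromoboration with B-bromo-9-BBN and protonolysis with AcOH, selective for the triple bond, gives the 2-bromoalkene F6 (the 6-bromohept-6-enethioate corresponding to F5, 4R,5S). Hydroxycarbonylation of the alkenyl bromide (PdCl2(PPh3)2, CO, H2O, Et3N, DMF, 60 °C), which tolerates the diene, gives 25.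

**Step 11.** Branching at C7 may push palladium to the terminal carbon and give the linear acid, and the thioester sulfur may slow the catalyst. The fallback sets out from 18 and returns at 19. Bromoboration and protonolysis (B-bromo-9-BBN, then AcOH) give S-ethyl (4R,5S)-6-bromo-5-[(E)-2-chloroethenyl]-2-(diethoxyphosphoryl)-4-[(3-methylbutanoyl)oxy]hept-6-enethioate F7. Hydroxycarbonylation of the alkenyl bromide under the conditions above, in which the alkenyl chloride is inert, gives 19.

**Step 10 (with step 9).** The free C8 hydroxyl may lactonise onto the γ-thioester with loss of ethanethiol before it is acylated. The fallback sets out from 11 and returns at 18, keeping C14 as an ester that does not lactonise. Alkylation of 11 with the sodium salt of tert-butyl (diethoxyphosphoryl)acetate gives tert-butyl (4R,5R)-5-[(E)-2-chloroethenyl]-2-(diethoxyphosphoryl)-4-[(triethylsilyl)oxy]hept-6-ynoate F8. HF·pyridine gives the hydroxy ester F9. Isovaleric anhydride 17 with DMAP gives the isovalerate F10. CF3CO2H gives (4R,5R)-5-[(E)-2-chloroethenyl]-2-(diethoxyphosphoryl)-4-[(3-methylbutanoyl)oxy]hept-6-ynoic acid F11. Thioesterification with 13 (DCC, DMAP) gives 18.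

## Further compounds

F1 | step 16 | S-ethyl (4R)-2-(diethoxyphosphoryl)-4-[(2R,3R)-2-[(1E)-5-[(tert-butyldiphenylsilyl)oxy]-2-(iodomethyl)pent-1-en-1-yl]-4-methylidene-5-oxooxolan-3-yl]-4-[(3-methylbutanoyl)oxy]butanethioate | C=C1C(=O)O[C@H](/C=C(/CI)CCCO[Si](c2ccccc2)(c2ccccc2)C(C)(C)C)[C@H]1[C@H](OC(=O)CC(C)C)CC(C(=O)SCC)P(=O)(OCC)OCC
F2 | step 20 | S-ethyl (4R)-4-[(2R,3R)-2-[(1E)-2-(acetoxymethyl)-5-hydroxypent-1-en-1-yl]-4-[(dimethylamino)methyl]-5-oxooxolan-3-yl]-2-methylidene-4-[(3-methylbutanoyl)oxy]butanethioate | CN(C)CC1C(=O)O[C@H](/C=C(/COC(C)=O)CCCO)[C@H]1[C@H](OC(=O)CC(C)C)CC(=C)C(=O)SCC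
F3 | step 20 | S-ethyl (4R)-4-[(2R,3R)-2-[(1E)-2-(acetoxymethyl)-5-oxopent-1-en-1-yl]-4-[(dimethylamino)methyl]-5-oxooxolan-3-yl]-2-methylidene-4-[(3-methylbutanoyl)oxy]butanethioate | CN(C)CC1C(=O)O[C@H](/C=C(/COC(C)=O)CCC=O)[C@H]1[C@H](OC(=O)CC(C)C)CC(=C)C(=O)SCC
F4 | step 20 | S-ethyl (4R)-4-[(2R,3R)-2-[(1E)-2-(acetoxymethyl)hexa-1,5-dien-1-yl]-4-[(dimethylamino)methyl]-5-oxooxolan-3-yl]-2-methylidene-4-[(3-methylbutanoyl)oxy]butanethioate | CN(C)CC1C(=O)O[C@H](/C=C(/COC(C)=O)CCC=C)[C@H]1[C@H](OC(=O)CC(C)C)CC(=C)C(=O)SCC
F5 | step 15 | S-ethyl (4R,5R)-5-[(1E)-6-[(tert-butyldiphenylsilyl)oxy]-3-methylidenehex-1-en-1-yl]-2-(diethoxyphosphoryl)-4-[(3-methylbutanoyl)oxy]hept-6-ynethioate | C#C[C@@H](/C=C/C(=C)CCCO[Si](c1ccccc1)(c1ccccc1)C(C)(C)C)[C@H](OC(=O)CC(C)C)CC(C(=O)SCC)P(=O)(OCC)OCC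
F6 | step 15 | S-ethyl (4R,5S)-6-bromo-5-[(1E)-6-[(tert-butyldiphenylsilyl)oxy]-3-methylidenehex-1-en-1-yl]-2-(diethoxyphosphoryl)-4-[(3-methylbutanoyl)oxy]hept-6-enethioate | C=C(Br)[C@@H](/C=C/C(=C)CCCO[Si](c1ccccc1)(c1ccccc1)C(C)(C)C)[C@H](OC(=O)CC(C)C)CC(C(=O)SCC)P(=O)(OCC)OCC
F7 | step 11 | S-ethyl (4R,5S)-6-bromo-5-[(E)-2-chloroethenyl]-2-(diethoxyphosphoryl)-4-[(3-methylbutanoyl)oxy]hept-6-enethioate | C=C(Br)[C@@H](/C=C/Cl)[C@H](OC(=O)CC(C)C)CC(C(=O)SCC)P(=O)(OCC)OCC
F8 | step 10 | tert-butyl (4R,5R)-5-[(E)-2-chloroethenyl]-2-(diethoxyphosphoryl)-4-[(triethylsilyl)oxy]hept-6-ynoate | C#C[C@@H](/C=C/Cl)[C@H](O[Si](CC)(CC)CC)CC(C(=O)OC(C)(C)C)P(=O)(OCC)OCC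
F9 | step 10 | tert-butyl (4R,5R)-5-[(E)-2-chloroethenyl]-2-(diethoxyphosphoryl)-4-hydroxyhept-6-ynoate | C#C[C@@H](/C=C/Cl)[C@H](O)CC(C(=O)OC(C)(C)C)P(=O)(OCC)OCC
F10 | step 10 | tert-butyl (4R,5R)-5-[(E)-2-chloroethenyl]-2-(diethoxyphosphoryl)-4-[(3-methylbutanoyl)oxy]hept-6-ynoate | C#C[C@@H](/C=C/Cl)[C@H](OC(=O)CC(C)C)CC(C(=O)OC(C)(C)C)P(=O)(OCC)OCC
F11 | step 10 | (4R,5R)-5-[(E)-2-chloroethenyl]-2-(diethoxyphosphoryl)-4-[(3-methylbutanoyl)oxy]hept-6-ynoic acid | C#C[C@@H](/C=C/Cl)[C@H](OC(=O)CC(C)C)CC(C(=O)O)P(=O)(OCC)OCC
A1 | alternative 1 | ten-membered dienone: 14-(tert-butyldimethylsilyloxy)-8-(4-methoxybenzyloxy)germacra-1(10),4-dien-6-one | O=C1/C=C(/C)CC/C=C(/CO[Si](C)(C)C(C)(C)C)C[C@@H](OCc2ccc(OC)cc2)C1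
A2 | alternative 2 | acyclic C6 allylic alcohol with C15 tert-butyldiphenylsilyl ether, C1 dioxolane, C12 tert-butyldimethylsilyl ether, C8 4-methoxybenzyl ether and C10 ethyl phosphonoacetate | O[C@H](/C=C(/CO[Si](c1ccccc1)(c1ccccc1)C(C)(C)C)CCC1OCCO1)[C@H](C(=C)CO[Si](C)(C)C(C)(C)C)[C@H](OCc1ccc(OC)cc1)CC(C(=O)OCC)P(=O)(OCC)OCC
A3 | alternative 3 | ten-membered dienyl S-ethyl thioester with the lactone masked as 6,12-bis(tert-butyldimethylsilyl) 2-methylene-1,4-diol, C15 4-methoxybenzyl ether and C8 isovalerate | C=C(CO[Si](C)(C)C(C)(C)C)[C@H]1[C@H](O[Si](C)(C)C(C)(C)C)/C=C(/COCc2ccc(OC)cc2)CC/C=C(/C(=O)SCC)C[C@H]1OC(=O)CC(C)C
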